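**Retrosynthetic overview**

1. Target 14 comes from rhodoxanthin 13, an achiral C2-symmetric dione: one Corey–Bakshi–Shibata mono-reduction in the last step sets the only stereocentre (3′S).
2. 13 comes from the C10 dialdehyde 10 and two copies of the C15 ring phosphonium salt 9 (double Wittig at C11=C12 and C11′=C12′), followed by dehydrogenation of the leuco dione 12 to the retro-polyene.
3. Ring formation (key step, 8 to 9): an acid-triggered C1–C6 closure of an acyclic 3-oxo psi end group in the epsilon mode (loss of H-4), started through the C3 carbonyl so the ring is formed already oxygenated at C3. Both six-membered end rings of 14 arise from this one operation (two copies of 9 are joined in step 6); no other ring is formed.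
4. The acyclic C15 chain 8 comes from the C10 unit 3 (acylation of isoprene with 3-methylbut-2-enoyl chloride) and the C5 acetoxy aldehyde 5 (Wittig).

Assumption: the racemic C6 centre of 9 and 12 and E/Z mixtures in the chain are carried through unseparated (SMILES show the E isomers), because both are erased or equilibrated when the retro-polyene 13 is formed.

**Route**

Step 1
Reactants: 1 isoprene; 2 3-methylbut-2-enoyl chloride
Product: 3 (6E)-8-chloro-2,6-dimethylocta-2,6-dien-4-one
Conditions: SnCl4 (5 mol%), CH2Cl2, −78 °C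
Reagents that add atoms: none
Why: Kondakov (Friedel–Crafts-type) acylation of a 1,3-diene, in which the SnCl4-activated acyl chloride attacks the CH2 terminus next to the methyl-bearing carbon of isoprene and the tertiary allyl cation takes up chloride at its primary end (1,4-addition) to give the trisubstituted E alkene, with no stereocentre formed.

Step 2
Reactants: 3 (6E)-8-chloro-2,6-dimethylocta-2,6-dien-4-one
Product: 4 [(2E)-3,7-dimethyl-5-oxoocta-2,6-dien-1-yl]triphenylphosphonium chloride
Conditions: PPh3 (1.05 equiv), MeCN, 60 °C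
Reagents that add atoms: triphenylphosphine, c1ccc(cc1)P(c1ccccc1)c1ccccc1
Why: SN2 quaternisation of a primary allylic chloride by PPh3 (phosphonium salt formation), the beta,beta-disubstituted enone being too hindered for phosphine conjugate addition.

Step 3
Reactants: 4 [(2E)-3,7-dimethyl-5-oxoocta-2,6-dien-1-yl]triphenylphosphonium chloride; 5 (2E)-4-acetoxy-2-methylbut-2-enal
Product: 7 (2E,4E,6E)-3,7,11-trimethyl-9-oxododeca-2,4,6,10-tetraen-1-yl acetate, via keto ylide 6 (not isolated)
Conditions: NaOMe (1.05 equiv, added last), CH2Cl2/MeOH, −30 °C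
Reagents that add atoms: none
Why: Wittig olefination run in Barbier mode, in which the allylic P–CH2 is the most acidic site and its semi-stabilised ylide 6 is intercepted at once by the unhindered enal 5 while the hindered enone and the allylic acetate are left alone, the E/Z ratio of the new double bond being irrelevant because that bond becomes a single bond in the retro-polyene.

Step 4
Reactants: 7 (2E,4E,6E)-3,7,11-trimethyl-9-oxododeca-2,4,6,10-tetraen-1-yl acetate
Product: 8 [(2E,4E,6E)-3,7,11-trimethyl-9-oxododeca-2,4,6,10-tetraen-1-yl]triphenylphosphonium bromide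
Conditions: PPh3·HBr (1.05 equiv), CH2Cl2/MeOH, 0 °C to rt
Reagents that add atoms: triphenylphosphine hydrobromide, [Br-].[PH+](c1ccccc1)(c1ccccc1)c1ccccc1
Why: Acid-mediated allylic substitution (SN1) of the kind used to turn polyenyl acetates into Wittig salts, in which HBr ionises the allylic acetate to a delocalised trienyl cation that PPh3 captures at the unhindered primary terminus faster than the cation loses a proton.

Step 5
Reactants: 8 [(2E,4E,6E)-3,7,11-trimethyl-9-oxododeca-2,4,6,10-tetraen-1-yl]triphenylphosphonium bromide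
Product: 9 [(2E,4E)-3-methyl-5-(2,6,6-trimethyl-4-oxocyclohex-2-en-1-yl)penta-2,4-dien-1-yl]triphenylphosphonium bromide (racemic)
Conditions: TfOH (20 mol%), CH2Cl2, −40 to 0 °C
Reagents that add atoms: none
Why: Proposed new method: O-protonation of the beta,beta-dimethyl enone makes C1 the tertiary end of a hydroxyallyl cation that is attacked by C6 of the 5,6-double bond in a 6-endo cation–olefin closure (the same C1–C6 bond and the same loss of H-4 as in the enzymatic epsilon-cyclisation of a psi end group, the cation closing in its cisoid form as in neryl-to-terpinyl cyclisations, whereas the five-ring alternative is a strained closure that would join two fully substituted carbons), after which the tertiary C5 cation loses H-4 to a dienol that ketonises to the conjugated 3-oxo ring and returns the proton; the closest known reaction types are the acid-catalysed pseudoionone-to-alpha-ionone cyclisation and Brønsted or Lewis acid-initiated enone–olefin cyclisations, and the new C6 stereocentre is formed racemic, which is harmless because it becomes sp2 in step 6.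

Step 6
Reactants: 9 [(2E,4E)-3-methyl-5-(2,6,6-trimethyl-4-oxocyclohex-2-en-1-yl)penta-2,4-dien-1-yl]triphenylphosphonium bromide (2.2 equiv); 10 (2E,4E,6E)-2,7-dimethylocta-2,4,6-trienedial
Product: 13 rhodoxanthin, via ring ylide 11 (not isolated), via leuco dione 12 (not isolated)
Conditions: NaOMe (2.5 equiv), CH2Cl2/MeOH, −10 °C to rt, Ar; then air (O2), rt; I2 (cat.), heptane, 80 °C
Reagents that add atoms: none
Why: Double Wittig olefination of the dialdehyde by the dienyl-stabilised ylide 11 (its P–CH2 is more acidic and far less hindered than the ring gamma-H at C6), followed in the same pot by base-mediated autoxidation in which deprotonation at C6 and C6′ gives the bis-dienolate of 12, the hydroquinone-like leuco form of the quinoid retro-polyene, which hands two electrons to O2, while iodine-catalysed equilibration and crystallisation deliver the (6E,6′E) all-E isomer and both racemic C6 centres disappear.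

Step 7
Reactants: 13 rhodoxanthin
Product: 14 (3′S)-3′-hydroxy-4′,5′-didehydro-4,5′-retro-β,β-caroten-3-one (eschscholtzxanthone)
Conditions: (R)-1-methyl-3,3-diphenyltetrahydro-1H,3H-pyrrolo[1,2-c][1,3,2]oxazaborole (0.2 equiv), catecholborane (0.55 equiv), CH2Cl2/toluene, −40 °C
Reagents that add atoms: none
Why: Corey–Bakshi–Shibata reduction, in which the catalyst–borane complex binds the carbonyl lone pair on the side of the saturated CH2 and delivers hydride to the Re face with the ring alkene as the large group, which sets 3′S, while the sub-stoichiometric borane stops mainly at the mono-alcohol of the C2-symmetric dione (unreacted 13 is recycled) and the s-trans ring enone undergoes only 1,2-reduction.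

**Compound list**

1 | isoprene (2-methylbuta-1,3-diene) | CC(=C)C=C | starting material
2 | 3-methylbut-2-enoyl chloride | CC(C)=CC(Cl)=O | starting material
3 | (6E)-8-chloro-2,6-dimethylocta-2,6-dien-4-one | CC(C)=CC(=O)C/C(C)=C/CCl | intermediate
4 | [(2E)-3,7-dimethyl-5-oxoocta-2,6-dien-1-yl]triphenylphosphonium chloride | CC(C)=CC(=O)C/C(C)=C/C[P+](c1ccccc1)(c1ccccc1)c1ccccc1.[Cl-] | intermediate
5 | (2E)-4-acetoxy-2-methylbut-2-enal | CC(=O)OC/C=C(C)/C=O | starting material
6 | [(2E)-3,7-dimethyl-5-oxoocta-2,6-dien-1-ylidene]triphenylphosphorane (keto ylide) | CC(C)=CC(=O)C/C(C)=C/C=P(c1ccccc1)(c1ccccc1)c1ccccc1 | intermediate (not isolated)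
7 | (2E,4E,6E)-3,7,11-trimethyl-9-oxododeca-2,4,6,10-tetraen-1-yl acetate | CC(C)=CC(=O)C/C(C)=C/C=C/C(C)=C/COC(C)=O | intermediate
8 | [(2E,4E,6E)-3,7,11-trimethyl-9-oxododeca-2,4,6,10-tetraen-1-yl]triphenylphosphonium bromide | CC(C)=CC(=O)C/C(C)=C/C=C/C(C)=C/C[P+](c1ccccc1)(c1ccccc1)c1ccccc1.[Br-] | intermediate
9 | [(2E,4E)-3-methyl-5-(2,6,6-trimethyl-4-oxocyclohex-2-en-1-yl)penta-2,4-dien-1-yl]triphenylphosphonium bromide (racemic at the ring CH) | CC1=CC(=O)CC(C)(C)C1/C=C/C(C)=C/C[P+](c1ccccc1)(c1ccccc1)c1ccccc1.[Br-] | intermediate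
10 | (2E,4E,6E)-2,7-dimethylocta-2,4,6-trienedial (C10 dialdehyde) | O=C/C(C)=C/C=C/C=C(C)/C=O | starting material
11 | [(2E,4E)-3-methyl-5-(2,6,6-trimethyl-4-oxocyclohex-2-en-1-yl)penta-2,4-dien-1-ylidene]triphenylphosphorane (ring ylide, racemic) | CC1=CC(=O)CC(C)(C)C1/C=C/C(C)=C/C=P(c1ccccc1)(c1ccccc1)c1ccccc1 | intermediate (not isolated)
12 | ε,ε-carotene-3,3′-dione (leuco dione; all-E chain; mixture of C6/C6′ stereoisomers) | CC1=CC(=O)CC(C)(C)C1/C=C/C(C)=C/C=C/C(C)=C/C=C/C=C(C)/C=C/C=C(C)/C=C/C1C(C)=CC(=O)CC1(C)C | intermediate (not isolated)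
13 | rhodoxanthin, (6E,6′E)-4′,5′-didehydro-4,5′-retro-β,β-carotene-3,3′-dione | CC1=CC(=O)CC(C)(C)\C1=C/C=C(C)/C=C/C=C(C)/C=C/C=C/C(C)=C/C=C/C(C)=C/C=C1/C(C)=CC(=O)CC1(C)C | intermediate
14 | (3′S,6E,6′E)-3′-hydroxy-4′,5′-didehydro-4,5′-retro-β,β-caroten-3-one (eschscholtzxanthone, CNP0279160.1) | CC1=CC(=O)CC(C)(C)\C1=C/C=C(C)/C=C/C=C(C)/C=C/C=C/C(C)=C/C=C/C(C)=C/C=C1/C(C)=C[C@@H](O)CC1(C)C | target

**Step count and risks**

Total step count: 7. Longest linear sequence: 7 steps (1 and 2 through 3, 4, 7, 8, 9 and 13 to 14); 5 and 10 are bought.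

The three steps most likely to fail are steps 5, 3 and 6.

The cyclisation in step 5 is unprecedented on this substrate. The acid may instead move the 5,6-double bond into conjugation with the ketone or oligomerise the triene. The fallback changes both the mechanism and the order. It sets out from 7: the ring is closed on the acetate before the phosphonium is made, without strong acid, by heating in toluene at 110 °C with pyridinium p-toluenesulfonate (5 mol%), so that the cross-conjugated dienol undergoes a 6π-electrocyclisation and ketonises to the ring acetate (2E,4E)-3-methyl-5-(2,6,6-trimethyl-4-oxocyclohex-2-en-1-yl)penta-2,4-dien-1-yl acetate F5. Treating F5 with PPh3·HBr as in step 4 then returns to the route at 9.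

In step 3 the ketone alpha-CH2 of 4 is nearly as acidic as the P–CH2. Its dienolate can expel PPh3 (vinylogous retro-Michael), and the enolisable product 7 can lose acetate in the same way. The fallback takes the ketone out of play and sets out from 3. Luche reduction (NaBH4, CeCl3·7H2O, MeOH, −20 °C) gives the chloro alcohol (6E)-8-chloro-2,6-dimethylocta-2,6-dien-4-ol F1, and PPh3 converts this to the hydroxy phosphonium chloride F2. NaOMe forms its ylide F3, which olefinates 5 to the hydroxy acetate F4. MnO2 (CH2Cl2, rt) re-oxidises the allylic alcohol, which returns to the route at 7.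

In step 6 the polyenolate formed by deprotonating 9 at the ring gamma-position can expel PPh3 before the ylide reacts, and the aerobic stage can oxygenate as well as dehydrogenate. The fallback carries the ring oxygen through the coupling as an alcohol and sets out from 9. Luche reduction (NaBH4, CeCl3·7H2O, MeOH, −20 °C) gives the hydroxy phosphonium bromide F6. Its ylide F7 (NaOMe, CH2Cl2/MeOH) olefinates 10 to ε,ε-carotene-3,3′-diol F8. MnO2 (CH2Cl2, rt) oxidises both allylic alcohols in the absence of base and returns to the route at 12, which is then aerated with catalytic NaOMe as in the second half of step 6 to give 13.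

Further compounds
F1 | step 3 | (6E)-8-chloro-2,6-dimethylocta-2,6-dien-4-ol (racemic) | CC(C)=CC(O)C/C(C)=C/CCl
F2 | step 3 | [(2E)-5-hydroxy-3,7-dimethylocta-2,6-dien-1-yl]triphenylphosphonium chloride (racemic) | CC(C)=CC(O)C/C(C)=C/C[P+](c1ccccc1)(c1ccccc1)c1ccccc1.[Cl-]
F3 | step 3 | [(2E)-5-hydroxy-3,7-dimethylocta-2,6-dien-1-ylidene]triphenylphosphorane (racemic) | CC(C)=CC(O)C/C(C)=C/C=P(c1ccccc1)(c1ccccc1)c1ccccc1
F4 | step 3 | (2E,4E,6E)-9-hydroxy-3,7,11-trimethyldodeca-2,4,6,10-tetraen-1-yl acetate (racemic) | CC(C)=CC(O)C/C(C)=C/C=C/C(C)=C/COC(C)=O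
F5 | step 5 | (2E,4E)-3-methyl-5-(2,6,6-trimethyl-4-oxocyclohex-2-en-1-yl)penta-2,4-dien-1-yl acetate (racemic) | CC1=CC(=O)CC(C)(C)C1/C=C/C(C)=C/COC(C)=O
F6 | step 6 | [(2E,4E)-5-(4-hydroxy-2,6,6-trimethylcyclohex-2-en-1-yl)-3-methylpenta-2,4-dien-1-yl]triphenylphosphonium bromide (stereoisomer mixture) | CC1=CC(O)CC(C)(C)C1/C=C/C(C)=C/C[P+](c1ccccc1)(c1ccccc1)c1ccccc1.[Br-]
F7 | step 6 | [(2E,4E)-5-(4-hydroxy-2,6,6-trimethylcyclohex-2-en-1-yl)-3-methylpenta-2,4-dien-1-ylidene]triphenylphosphorane (stereoisomer mixture) | CC1=CC(O)CC(C)(C)C1/C=C/C(C)=C/C=P(c1ccccc1)(c1ccccc1)c1ccccc1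
F8 | step 6 | ε,ε-carotene-3,3′-diol (all-E chain; stereoisomer mixture) | CC1=CC(O)CC(C)(C)C1/C=C/C(C)=C/C=C/C(C)=C/C=C/C=C(C)/C=C/C=C(C)/C=C/C1C(C)=CC(O)CC1(C)C
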